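At late times the target and second product of a flask together count the partner spent, each unit of partner giving one of either. The charge holds 1.05 equiv of partner against 2.00 of the two substrates together, so partner is the limiting reagent and the yield of target is the share of partner that goes to target.

| setting | noon | spring | dawn | midnight |
|---|---|---|---|---|
| starting material | 0.10 M | 0.10 M | 0.10 M (fed, over 64.0 s) | 0.10 M |
| second substrate | 1.00 equiv | 1.00 equiv (fed, over 64.0 s) | 1.00 equiv | 1.00 equiv |
| partner | 1.05 equiv | 1.05 equiv | 1.05 equiv | 1.05 equiv |
| precatalyst | 0.5 mol% | 0.5 mol% | 0.5 mol% | 0.5 mol% |
| remark | one stirred flow tank at steady state, fed with the mixture as stated, mean residence time 80 s | a stirred flask in which second substrate is dosed at a steady rate over 64.0 s without added volume, worked up at 80 s | all but starting material at the start; starting material goes in evenly over 64.0 s, the run ends at 80 s | everything together in a closed stirred flask, run for 80 s |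
| time |  | 80 s | 80 s | 80 s |

* the set-up with the highest amount of target at the outlet or at the end, in percent of the starting material put in ("none" if the first two lie within 2 percentage points) (noon / spring / dawn / midnight / none)
* amount of target at the outlet or at the end, in percent of the starting material put in, noon
* amount of target at the outlet or at the end, in percent of the starting material put in, spring
* amount of target at the outlet or at the end, in percent of the starting material put in, dawn
* amount of target at the outlet or at the end, in percent of the starting material put in, midnight

- percentages count the starting material that a species holds: one spent catalyst counts as two
- the stated concentrations are those of everything mixed, before any reaction; amounts are the same in each set-up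
- the feed brings no volume worth counting
- run time (spring): 80 s

    starting material + free catalyst ⇌ catalyst intermediate A (K1 = 6.7 M⁻¹, k1 = 960 M⁻¹ s⁻¹)
    partner + catalyst intermediate A → free catalyst + target (k2 = 390 M⁻¹ s⁻¹)
    second substrate + free catalyst ⇌ catalyst intermediate B (K3 = 2300 M⁻¹, k3 = 380 M⁻¹ s⁻¹)
    partner + catalyst intermediate B → free catalyst + second product (k4 = 1100 M⁻¹ s⁻¹)
    precatalyst → free catalyst (k5 = 0.063 s⁻¹)
    starting material + catalyst intermediate A → spent catalyst (k6 = 0.11 M⁻¹ s⁻¹)

So I counted lifetimes. Taking partner at half its charge, I had catalyst intermediate A fall back in 0.00698 s but meet partner in 0.0488 s, so the share going forward is:

φ = 0.125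

Catalyst intermediate B falls back in 6.05 s and meets partner in 0.0173 s, so I counted nearly all of it as going forward. My selectivity factor, target made per second product made at equal [starting material] and [second substrate], was then

S = φ·k1/k3 = 0.316

I turned the question round: by this reckoning target leads where [starting material]/[second substrate] exceeds 3.17. The midnight flask starts at one, and holding that ratio gives 25.2 %.

For dawn I assumed that partner lasts about one precatalyst half-life, 11.0 s, with starting material as fed by then and second substrate at half its charge. The ratio is then 0.344, which gives 10.3 %.

For spring the same time gives a ratio of 5.82. But [second substrate] keeps growing during the feed, so I took this as a rough ceiling: 68.0 %. For the noon tank, which works at its outlet [partner], I took the closed-flask figure as a cap: 25.2 %. My choice was spring.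

The forecast chose spring, with 16 % for noon, 55 % for spring, 11 % for dawn and 28 % for midnight, holding that "the closed flask gives a middling share".

The highest target stood in spring, at 54.5 %, against 17.0 % for noon, 10.3 % for dawn and 27.8 % for midnight. At 80.0 s the spring flask held 0 % of its partner, with 45.5 % of its starting material left. For the dawn flask with 0.630 equiv of partner the capture time stretches, so I reckon S at 0.199 and the target at 4.04 %. That flask ended at 2.23 %, with 98 % of its starting material left.

Its constants were chosen freely; no experiment stands behind them.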